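If the step from Z and Q is the slow one, this flask runs on two half-lives; here is what it holds.

    L + G → E + Z (k1 = 0.00519 M⁻¹ s⁻¹)
    X ⇌ E, rate k2*(cs2 - [E]) while solid is left; crystals form when [E] > cs2 (cs2 = 0.25 M, k2 = 1.45 × 10⁻⁴ s⁻¹)
    Z + Q ⇌ G + D (K3 = 0.251, k3 = 1.43 × 10⁻⁴ M⁻¹ s⁻¹)
    E ⇌ J (K4 = 11.5, k4 = 6.96 × 10⁻⁶ s⁻¹)

L 0.26 M; Q 1.00 equiv; Z 10 mol%; time 40 h; volume of the second phase over the first 1.0

- what is said of E includes X
- in the second phase: Q, D; everything else is in the first
- charges count per volume of the first phase; a concentration in a rate is the amount of a species over the volume of its own phase; every rate counts per litre of the first phase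
- X is a solid; its amount is given per volume of the solution
- run time (flask): 40 h

- ochre: doubling the dissolution coefficient of step 2, all else as stated
- grey: doubling the solubility in step 2, all else as stated
- amber: doubling the amount of Q, all else as stated

1. how much E and X together there is at 40 h, in percent of the L charged
2. the change that raises the amount of E and X together at 40 h, in percent of the L charged most ("none" if none brings more than 2 percentage points) (ochre / grey / amber / none)
3. amount of E and X together at 40 h, in percent of the L charged, after amber

- As charged, G was spent with a half-life of 0.14 h, far faster than Z turned into G, at 5.2 h, so I took nearly all of the catalyst to rest as Z (the resting state) and the step from Z and Q to be rate-limiting.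
- With [Z] held near 0.0260 M and the way back of that step dropped in my reckoning, I had [Q] and [L] fall together, pseudo-first-order, with a supply half-life of 51.8 h.
- I had E leave for J with a loss half-life of 27.7 h; the rate constant of the way back is ten times smaller, so I dropped it.
- I carried their ratio 1.87, supply half-life over loss half-life.
- In my reckoning E grows with the supply early on and late falls with the supply half-life, the longer of the two; the join is the decay factor of Q minus that of E, divided by the ratio less one.
- At 40 h those factors were 58.5% and 36.7%, which gave me 25.0% of the L charged.
- That is 0.0651 M of E, less than the solubility 0.25 M, so I expected no crystals and nothing from ochre or grey.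
- Amber doubles the supply in my reckoning, so I picked it and reckoned 50.0%, a figure that spends 83.0% of the L.
- The forecast gave 24.3% (22.5% to 26%), amber as best, and 44% (41% to 47%) after amber, lower than my figure for amber, reasoning that “G stays small”.
- The flask gave 24.2%, amber as best and 43.8% after amber, and at 40.0 h it held 60% of its Q, beside my factor of 58.5%. In the neighbour with 25 mol% of Z, the supply half-life drops to 20.7 h and the ratio to 0.749, so the same join gives 41.8%; that flask stood at 39.7%.

The numbers of this flask are assumed, and the outcome is calculated.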